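## Analysis of the target

Target 23 is a flavanone. Its ring C (O1, C2, C3, C4, C4a, C8a) is a chroman-4-one fused to benzene ring A, which carries methoxy groups on C5, C6 and C7 and a single hydrogen on C8; the 3,4-dimethoxyphenyl ring B sits on C2. C2 is the only stereocentre and is S. It is benzylic, bonded to O1 and β to the C4 carbonyl, and with no second centre to relay from, its configuration must come from a reagent or catalyst. Once the ketone is present, base or strong acid can open the O1–C2 bond by retro-oxa-Michael reaction to the achiral 2'-hydroxychalcone, so the ketone is best unveiled last and under neutral conditions. Both arenes are electron-rich: C2 (para to a ring B methoxy group) and C4 (ortho and para to the oxygens on C5, C7 and C8a) ionise easily, the rings are oxidisable, and five methyl ethers rule out strong Lewis acids. The difficulty is twofold: ring A is a pentasubstituted benzene with its substituents in a fixed order, and C2 must be set and then kept from ionising or ring-opening. The strategy rests on ring A. Read from C8a, its substituents are O1, the C4 chain on C4a, methoxy on C5, C6 and C7, then hydrogen on C8. This is the order in which a cyclobutenone (C8a with its oxygen, C6, C7, C8) and a 1-methoxyalkyne (C4a with its chain, C5 with its methoxy) deliver their atoms in a vinylketene benzannulation.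

## Retrosynthetic reasoning

The first step back changes an oxidation level, not a bond: 23 is traced to the flavan-4-ol 22 and on to its silyl ether 21. While C4 is a protected carbinol, C2 is not β to a carbonyl, so neither retro-oxa-Michael opening nor elimination of the C2 oxygen can occur during ring closure. The forward steps are a desilylation and a neutral alcohol oxidation in which both C4 epimers converge.

Ring C of 21 is opened at O1–C2, giving the phenol alcohol 19, activated in the forward sense as the oxyphosphonium betaine 20. This cut is preferred to C2–C3 or C4–C4a because it leaves a 1,3-dioxygenated three-carbon chain on C4a, which acyclic carbonyl chemistry builds easily. It also gives the ring-closing role to the phenol oxygen that the benzannulation creates anyway. The forward reaction must substitute at a benzylic carbon with clean inversion, so the carbinol of 19 has to be R to arrive at the S centre of 23. Compound 19 comes from 18 by removing a triethylsilyl group next to a triisopropylsilyl group; the two groups are chosen for this difference in lability.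

Ring A of 18 is then dismantled completely. Cutting C4a–C8a and C5–C6, with C8–C8a as the bond that finally closes the ring, leads to 2,3-dimethoxycyclobutenone 4 and the ynol ether 13. The cut is made here because every position of ring A is then fixed by which atom comes from which partner, so no substitution or metalation on a crowded polyoxygenated arene is needed. The O1 phenol arises from the ketene carbonyl, ready for the later ring closure. The forward cascade runs 4 → 14 → 15 → 16 → 17 → 18. It needs one regiochemistry of ketene–alkyne union, an alkyne partner without free hydroxyl groups, and an alkyne that does not fragment on heating. The C4 oxygen is carried as a silyl ether and not as a ketone, because an alkynone would be too electron-poor to add to the ketene.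

The ynol ether 13 is cut between the alkyne and the carbinol carbon. It is the silyl ether of 12, the adduct of lithium methoxyacetylide 11 with aldehyde 9; 11 is generated in the flask from chloroacetaldehyde dimethyl acetal 10. A methyl ynol ether is required because C5 of 23 carries methoxy, and a methyl ether has no β-hydrogen for retro-ene fragmentation. The addition creates the future C4 carbinol without control, which is acceptable because this centre ends as a carbonyl.

Aldehyde 9 is the reduced form of ester 7, the silyl ether of hydroxy ester 6. The only stereocentre of the synthesis is cut back to the prochiral ketone of keto ester 5. Asymmetric hydrogenation of a β-keto ester is among the most dependable ways to set a benzylic carbinol, and ring B with both its methoxy groups is bought in 5.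

Cyclobutenone 4 is traced through acetate 3 and alcohol 2 to dimethyl squarate 1. Compound 1 already contains the four-membered ring and the two vicinal methoxy groups that become the C6 and C7 substituents. The forward steps only have to take one carbonyl down to CH2.

## Alternatives that were turned down

Alternative 1: Ring C is disconnected at C4a–C4, C3–C4 and O1–C2, with the carbonyl carbon supplied by carbon monoxide A4.
- **Forward key step:** 2-iodo-3,4,5-trimethoxyphenol A2, A4 and 4-ethynyl-1,2-dimethoxybenzene A3 are joined by palladium-catalysed carbonylative alkyne coupling under amine base. The phenol oxygen then adds 6-endo to the alkynone, giving 5,6,7,3',4'-pentamethoxyflavone A1.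
- **For it:** ring A is bought with the correct pattern, the three components are simple, and the full skeleton is reached in two or three steps. On step economy and convergence this alternative is clearly stronger than the chosen route.
- **Against it:** A1 is flat at C2. The only stereocentre would have to be created last, by enantioselective 1,4-reduction of the C2=C3 bond of a vinylogous ester. Such reductions tend to run on to the C4 alcohol (forcing a re-oxidation), the C5 methoxy group hinders carbonyl coordination, and the reduced product can ring-open. Five-ring closure can also compete in the annulation, and A4 must be handled under pressure.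
- **Comparison:** the chosen strategy is longer, but it sets C2 in the first step of its longer arm on a well-behaved substrate class and never passes through an achiral ring C. Its ring A construction also does not depend on an arene with the right pattern being available.

Alternative 2: Ring C is disconnected at O1–C8a.
- **Forward key step:** the C2 hydroxyl of (1S,3S)-1-(6-bromo-2,3,4-trimethoxyphenyl)-3-(3,4-dimethoxyphenyl)propane-1,3-diol A6 is coupled with the aryl bromide by palladium-catalysed C–O bond formation. This gives (2S,4S)-2-(3,4-dimethoxyphenyl)-5,6,7-trimethoxychroman-4-ol A5.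
- **For it:** no bond to C2 is made or broken, so its configuration is retained. This is safer than an inversion at a cation-prone para-methoxybenzylic carbon, and on this point the alternative is stronger than the chosen route. Ring size alone distinguishes the two hydroxyl groups.
- **Against it:** the nucleophile is a secondary alcohol with β-hydrogens and the electrophile is a very electron-rich, ortho-substituted aryl bromide. Oxidative addition is slowed, and β-hydride elimination from the palladium alkoxide (giving ketone and reduced arene) competes with C–O reductive elimination. The free C4 hydroxyl can also bind the metal. A6 needs two controlled stereocentres although only one survives, plus a regioselective arene bromination, and A5 must still be oxidised to 23.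
- **Comparison:** the step count is similar or slightly lower. The chosen strategy offers in its place a ring closure without metal catalysis on a deactivated arene, an irrelevant C4 configuration, and a ring A pattern fixed by construction.

Alternative 3: Ring C is disconnected at C3–C4 and O1–C2 as a [4+2] cycloaddition.
- **Forward key step:** 2-(hydroxymethyl)-3,4,5-trimethoxyphenol A8 is dehydrated by a chiral BINOL-derived phosphoric acid to the ortho-quinone methide 3,4,5-trimethoxy-6-methylidenecyclohexa-2,4-dien-1-one A10. This adds to 3,4-dimethoxystyrene A9 to give (2S)-2-(3,4-dimethoxyphenyl)-5,6,7-trimethoxychromane A7.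
- **For it:** it is the shortest route to ring C, it is convergent, and C2 is set by a catalyst in the ring-forming step. On brevity it is stronger than the chosen route.
- **Against it:** A7 has CH2 at C4. The ketone would need a late benzylic oxidation at C4 in the presence of C2–H, which is benzylic, α to oxygen and para to a methoxy group, and so is the more hydridic position. Two oxidisable arenes are also present. A10 has an unsubstituted methide carbon, so it is short-lived, oligomerises readily and is held only loosely by the chiral acid. With the electron-rich A9 the addition is likely stepwise through a benzylic cation, which weakens facial control, and A9 polymerises under acid.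
- **Comparison:** the chosen strategy is much longer, but it carries the C4 oxygen from the start and ends with a plain alcohol oxidation, avoiding an unsolved site-selective C–H oxidation.

Key step: step 9

Assumption: the carbinol carbon that becomes C4 is formed without stereocontrol in step 7 and is carried as both epimers (RS in names, undefined in SMILES) until it is oxidised in step 13.

## Route

Step 1
Reactants: 1 dimethyl squarate
Product: 2 4-hydroxy-2,3-dimethoxycyclobut-2-en-1-one (racemic)
Conditions: LiAlH(OtBu)3, THF, −78 °C; aq. potassium sodium tartrate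
Reagents that add atoms: none
Why: Chemoselective 1,2-reduction of one carbonyl of the squarate by a bulky alkoxyaluminium hydride; the remaining carbonyl of 2 is a deactivated vinylogous ester, so reduction should stop at the mono-alcohol. The new centre is racemic and is removed in step 3; 2 is acid-sensitive and is used crude.

Step 2
Reactants: 2 4-hydroxy-2,3-dimethoxycyclobut-2-en-1-one
Product: 3 2,3-dimethoxy-4-oxocyclobut-2-en-1-yl acetate (racemic)
Conditions: Ac2O, pyridine, DMAP (cat.), CH2Cl2, 0 °C
Reagents that add atoms: acetic anhydride CC(=O)OC(C)=O
Why: DMAP-catalysed O-acylation turns the hydroxyl into a group that can be expelled reductively. The basic medium avoids the acid-triggered rearrangement of 2 to a cyclobutenedione.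

Step 3
Reactants: 3 2,3-dimethoxy-4-oxocyclobut-2-en-1-yl acetate
Product: 4 2,3-dimethoxycyclobut-2-en-1-one
Conditions: SmI2, THF–MeOH, −78 °C
Reagents that add atoms: none
Why: SmI2 reductive cleavage of an α-acyloxy ketone: two single-electron transfers expel acetate from the carbon next to the carbonyl and methanol protonates that carbon. The low temperature keeps the cyclobutenone ring closed.

Step 4
Reactants: 5 ethyl 3-(3,4-dimethoxyphenyl)-3-oxopropanoate
Product: 6 ethyl (3R)-3-(3,4-dimethoxyphenyl)-3-hydroxypropanoate
Conditions: H2 (50 atm), RuCl2[(S)-BINAP](dmf)n (0.5 mol %), EtOH, 60 °C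
Reagents that add atoms: none
Why: Noyori asymmetric hydrogenation of a β-keto ester; chelation of the keto ester to the BINAP ruthenium hydride fixes the face of hydride delivery. (S)-BINAP is expected to give the R carbinol, because the face attacked is the same as for alkyl β-keto esters while the aryl group outranks the ester-bearing methylene and reverses the descriptor.

Step 5
Reactants: 6 ethyl (3R)-3-(3,4-dimethoxyphenyl)-3-hydroxypropanoate
Product: 7 ethyl (3R)-3-(3,4-dimethoxyphenyl)-3-(triethylsilyloxy)propanoate
Conditions: Et3SiCl, imidazole, DMF, 0 °C to rt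
Reagents that add atoms: chlorotriethylsilane CC[Si](Cl)(CC)CC
Why: Standard imidazole-promoted silylation of a secondary alcohol. The triethylsilyl ether survives hydride, acetylide and heat, yet can later be removed next to a triisopropylsilyl ether.

Step 6
Reactants: 7 ethyl (3R)-3-(3,4-dimethoxyphenyl)-3-(triethylsilyloxy)propanoate
Product: 9 (3R)-3-(3,4-dimethoxyphenyl)-3-(triethylsilyloxy)propanal, via aluminium hemiacetal 8 (not isolated)
Conditions: i-Bu2AlH, CH2Cl2, −78 °C; MeOH, then aq. potassium sodium tartrate
Reagents that add atoms: none
Why: Partial reduction of an ester with i-Bu2AlH; the tetrahedral aluminium hemiacetal 8 persists at −78 °C and releases the aldehyde only on work-up. The β-silyloxy aldehyde is used at once to avoid β-elimination.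

Step 7
Reactants: 9 (3R)-3-(3,4-dimethoxyphenyl)-3-(triethylsilyloxy)propanal; 10 chloroacetaldehyde dimethyl acetal
Product: 12 (3RS,5R)-5-(3,4-dimethoxyphenyl)-1-methoxy-5-(triethylsilyloxy)pent-1-yn-3-ol, via lithium methoxyacetylide 11 (not isolated)
Conditions: 10, LiNEt2 (3 equiv, from Et2NH and n-BuLi), THF, 0 °C; then 9, −78 °C; aq. NaHCO3
Reagents that add atoms: none
Why: Three equivalents of amide convert 10 into acetylide 11 by loss of methanol, loss of HCl and metalation; 11 then adds 1,2 to the aldehyde. No useful 1,3-induction is expected and none is needed, so both C3 epimers are taken on; the basic work-up protects the hydroxy ynol ether from Meyer–Schuster-type rearrangement.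

Step 8
Reactants: 12 (3RS,5R)-5-(3,4-dimethoxyphenyl)-1-methoxy-5-(triethylsilyloxy)pent-1-yn-3-ol
Product: 13 (3RS,5R)-5-(3,4-dimethoxyphenyl)-1-methoxy-5-(triethylsilyloxy)-3-(triisopropylsilyloxy)pent-1-yne
Conditions: i-Pr3SiCl, imidazole, DMAP (cat.), DMF, rt to 40 °C
Reagents that add atoms: chlorotriisopropylsilane CC(C)[Si](Cl)(C(C)C)C(C)C
Why: Imidazole-promoted silylation of a propargylic alcohol under mildly basic, Lewis-acid-free conditions that the ynol ether tolerates. The triisopropylsilyl ether removes the last free hydroxyl before the ketene step and outlasts the later triethylsilyl cleavage.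

Step 9
Reactants: 4 2,3-dimethoxycyclobut-2-en-1-one; 13 (3RS,5R)-5-(3,4-dimethoxyphenyl)-1-methoxy-5-(triethylsilyloxy)-3-(triisopropylsilyloxy)pent-1-yne
Product: 18 2-[(1RS,3R)-3-(3,4-dimethoxyphenyl)-3-(triethylsilyloxy)-1-(triisopropylsilyloxy)propyl]-3,4,5-trimethoxyphenol, via vinylketene 14 (not isolated), via vinylcyclobutenone 15 (not isolated), via dienylketene 16 (not isolated), via cyclohexadienone 17 (not isolated)
Conditions: 4 (1.3 equiv), PhMe, 110 then 140 °C, sealed tube; then K2CO3, MeOH, 0 °C
Reagents that add atoms: none
Why: On heating, 4 undergoes 4π electrocyclic opening to vinylketene 14, whose ketene C=C adds in a [2+2] cycloaddition to ynol ether 13 with the carbonyl carbon bonding to the chain-bearing alkyne carbon, giving vinylcyclobutenone 15 (C4a–C8a and C5–C6 formed). A second 4π opening of 15 cleaves the former carbonyl–C2 bond of 4 to give dienylketene 16, which closes ring A by thermal disrotatory 6π electrocyclisation between the ketene carbon and the terminal CH2 (C8a–C8) to dienone 17, and tautomerisation gives phenol 18. The closest known reaction type is the Danheiser benzannulation of cyclobutenones with alkoxy- and siloxyalkynes. The step needs one regiochemistry of ketene–alkyne union, and the polarisation of the ynol ether secures it: the oxygen lone pair makes the carbon remote from oxygen nucleophilic, so the chain ends up ortho to the new hydroxyl and the alkyne methoxy on C5. It also needs the vinyl group of 15 to rotate inward in the second opening, and the methoxy group on the same quaternary carbon, a donor that prefers outward rotation, secures the Z dienylketene that can cyclise. No stereocentre is created that survives (the quaternary carbon of 15 becomes sp2), the R carbinol is remote and untouched, and both epimers at the silyloxy carbon react alike. The methyl ynol ether has no β-hydrogen for retro-ene loss of an alkene and both hydroxyls are silylated, so neither partner is consumed by the ketene or by heat. The closing K2CO3/MeOH treatment only cleaves any aryl ester formed when the product phenol traps 14.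

Step 10
Reactants: 18 2-[(1RS,3R)-3-(3,4-dimethoxyphenyl)-3-(triethylsilyloxy)-1-(triisopropylsilyloxy)propyl]-3,4,5-trimethoxyphenol
Product: 19 2-[(1RS,3R)-3-(3,4-dimethoxyphenyl)-3-hydroxy-1-(triisopropylsilyloxy)propyl]-3,4,5-trimethoxyphenol
Conditions: HF·pyridine, pyridine, THF, 0 °C
Reagents that add atoms: none
Why: Selective desilylation: the less hindered triethylsilyl ether is cleaved much faster than the triisopropylsilyl ether. The pyridine buffer keeps the medium too weakly acidic to ionise either benzylic C–O bond.

Step 11
Reactants: 19 2-[(1RS,3R)-3-(3,4-dimethoxyphenyl)-3-hydroxy-1-(triisopropylsilyloxy)propyl]-3,4,5-trimethoxyphenol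
Product: 21 (2S,4RS)-2-(3,4-dimethoxyphenyl)-5,6,7-trimethoxy-4-(triisopropylsilyloxy)chromane, via oxyphosphonium betaine 20 (not isolated)
Conditions: PPh3, DIAD, PhMe, 0 °C
Reagents that add atoms: none
Why: Intramolecular Mitsunobu etherification: the phenol protonates the phosphine–azodicarboxylate adduct, the benzylic alcohol is activated as oxyphosphonium 20, and the phenoxide displaces it in a 6-exo-tet SN2 closure of ring C. Inversion converts the R carbinol into the S centre at C2; the non-polar solvent and low temperature are chosen to disfavour ionisation.

Step 12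
Reactants: 21 (2S,4RS)-2-(3,4-dimethoxyphenyl)-5,6,7-trimethoxy-4-(triisopropylsilyloxy)chromane
Product: 22 (2S,4RS)-2-(3,4-dimethoxyphenyl)-5,6,7-trimethoxychroman-4-ol
Conditions: Bu4NF, THF, 0 °C to rt
Reagents that add atoms: none
Why: Fluoride cleavage of the silyl ether under non-acidic conditions, so the acid-labile benzylic ether at C2 and the C4 carbinol are not ionised. C2 is not touched.

Step 13
Reactants: 22 (2S,4RS)-2-(3,4-dimethoxyphenyl)-5,6,7-trimethoxychroman-4-ol
Product: 23 (2S)-5,6,7,3',4'-pentamethoxyflavanone
Conditions: Dess–Martin periodinane, NaHCO3, CH2Cl2, 0 °C to rt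
Reagents that add atoms: none
Why: Dess–Martin oxidation of a secondary benzylic alcohol; both C4 epimers converge on the ketone. The buffered, near-neutral medium gives no opportunity for retro-oxa-Michael opening, so the C2 configuration should be preserved.

## Compound list

1 | dimethyl squarate (3,4-dimethoxycyclobut-3-ene-1,2-dione) | COC1=C(OC)C(=O)C1=O | starting material
2 | 4-hydroxy-2,3-dimethoxycyclobut-2-en-1-one (racemic) | COC1=C(OC)C(=O)C1O | intermediate
3 | 2,3-dimethoxy-4-oxocyclobut-2-en-1-yl acetate (racemic) | COC1=C(OC)C(=O)C1OC(C)=O | intermediate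
4 | 2,3-dimethoxycyclobut-2-en-1-one | COC1=C(OC)C(=O)C1 | intermediate
5 | ethyl 3-(3,4-dimethoxyphenyl)-3-oxopropanoate | CCOC(=O)CC(=O)c1ccc(OC)c(OC)c1 | starting material
6 | ethyl (3R)-3-(3,4-dimethoxyphenyl)-3-hydroxypropanoate | CCOC(=O)C[C@@H](O)c1ccc(OC)c(OC)c1 | intermediate
7 | ethyl (3R)-3-(3,4-dimethoxyphenyl)-3-(triethylsilyloxy)propanoate | CCOC(=O)C[C@@H](O[Si](CC)(CC)CC)c1ccc(OC)c(OC)c1 | intermediate
8 | aluminium hemiacetal, [(3R)-3-(3,4-dimethoxyphenyl)-1-ethoxy-3-(triethylsilyloxy)propoxy]diisobutylaluminium (not isolated) | CCOC(O[Al](CC(C)C)CC(C)C)C[C@@H](O[Si](CC)(CC)CC)c1ccc(OC)c(OC)c1 | intermediate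
9 | (3R)-3-(3,4-dimethoxyphenyl)-3-(triethylsilyloxy)propanal | O=CC[C@@H](O[Si](CC)(CC)CC)c1ccc(OC)c(OC)c1 | intermediate
10 | chloroacetaldehyde dimethyl acetal (2-chloro-1,1-dimethoxyethane) | COC(CCl)OC | starting material
11 | lithium methoxyacetylide (not isolated) | [Li]C#COC | intermediate
12 | (3RS,5R)-5-(3,4-dimethoxyphenyl)-1-methoxy-5-(triethylsilyloxy)pent-1-yn-3-ol (both C3 epimers) | COC#CC(O)C[C@@H](O[Si](CC)(CC)CC)c1ccc(OC)c(OC)c1 | intermediate
13 | (3RS,5R)-5-(3,4-dimethoxyphenyl)-1-methoxy-5-(triethylsilyloxy)-3-(triisopropylsilyloxy)pent-1-yne (both C3 epimers) | COC#CC(O[Si](C(C)C)(C(C)C)C(C)C)C[C@@H](O[Si](CC)(CC)CC)c1ccc(OC)c(OC)c1 | intermediate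
14 | vinylketene, 2,3-dimethoxybuta-1,3-dien-1-one (not isolated) | C=C(OC)C(OC)=C=O | intermediate
15 | vinylcyclobutenone, 3,4-dimethoxy-4-(1-methoxyethenyl)-2-[(1RS,3R)-3-(3,4-dimethoxyphenyl)-3-(triethylsilyloxy)-1-(triisopropylsilyloxy)propyl]cyclobut-2-en-1-one (not isolated) | C=C(OC)C1(OC)C(OC)=C(C(O[Si](C(C)C)(C(C)C)C(C)C)C[C@@H](O[Si](CC)(CC)CC)c2ccc(OC)c(OC)c2)C1=O | intermediate
16 | dienylketene, (3Z)-3,4,5-trimethoxy-2-[(1RS,3R)-3-(3,4-dimethoxyphenyl)-3-(triethylsilyloxy)-1-(triisopropylsilyloxy)propyl]hexa-1,3,5-trien-1-one (not isolated) | C=C(OC)/C(OC)=C(OC)\C(=C=O)C(O[Si](C(C)C)(C(C)C)C(C)C)C[C@@H](O[Si](CC)(CC)CC)c1ccc(OC)c(OC)c1 | intermediate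
17 | cyclohexadienone, 3,4,5-trimethoxy-2-[(1RS,3R)-3-(3,4-dimethoxyphenyl)-3-(triethylsilyloxy)-1-(triisopropylsilyloxy)propyl]cyclohexa-2,4-dien-1-one (not isolated) | O=C1CC(OC)=C(OC)C(OC)=C1C(O[Si](C(C)C)(C(C)C)C(C)C)C[C@@H](O[Si](CC)(CC)CC)c1ccc(OC)c(OC)c1 | intermediate
18 | 2-[(1RS,3R)-3-(3,4-dimethoxyphenyl)-3-(triethylsilyloxy)-1-(triisopropylsilyloxy)propyl]-3,4,5-trimethoxyphenol (both C1 epimers) | COc1c(OC)c(OC)cc(O)c1C(O[Si](C(C)C)(C(C)C)C(C)C)C[C@@H](O[Si](CC)(CC)CC)c1ccc(OC)c(OC)c1 | intermediate
19 | 2-[(1RS,3R)-3-(3,4-dimethoxyphenyl)-3-hydroxy-1-(triisopropylsilyloxy)propyl]-3,4,5-trimethoxyphenol (both C1 epimers) | COc1c(OC)c(OC)cc(O)c1C(O[Si](C(C)C)(C(C)C)C(C)C)C[C@@H](O)c1ccc(OC)c(OC)c1 | intermediate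
20 | oxyphosphonium betaine of 19, phenoxide with the (R) benzylic oxygen bound to triphenylphosphonium (not isolated) | COc1c(OC)c(OC)cc([O-])c1C(O[Si](C(C)C)(C(C)C)C(C)C)C[C@@H](O[P+](c1ccccc1)(c1ccccc1)c1ccccc1)c1ccc(OC)c(OC)c1 | intermediate
21 | (2S,4RS)-2-(3,4-dimethoxyphenyl)-5,6,7-trimethoxy-4-(triisopropylsilyloxy)chromane (both C4 epimers) | COc1ccc([C@@H]2CC(O[Si](C(C)C)(C(C)C)C(C)C)c3c(cc(OC)c(OC)c3OC)O2)cc1OC | intermediate
22 | (2S,4RS)-2-(3,4-dimethoxyphenyl)-5,6,7-trimethoxychroman-4-ol (both C4 epimers) | COc1ccc([C@@H]2CC(O)c3c(cc(OC)c(OC)c3OC)O2)cc1OC | intermediate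
23 | (2S)-5,6,7,3',4'-pentamethoxyflavanone, (2S)-2-(3,4-dimethoxyphenyl)-5,6,7-trimethoxychroman-4-one | COc1ccc([C@@H]2CC(=O)c3c(cc(OC)c(OC)c3OC)O2)cc1OC | target

## Step count and least certain steps

Total: 13 steps. Longest linear sequence: 10 steps (steps 4 to 13, from keto ester 5). The cyclobutenone arm is 3 steps (steps 1 to 3).

**Step 9 (key step).** The most likely failure is a slow first ring opening. Cyclobutenone 4 is a vinylogous ester with no donor on its saturated carbon, so forcing temperatures may be needed. At those temperatures the new phenol can be acylated by ketene 14, the ketene can dimerise, and the ortho-hydroxybenzylic silyl ether of the product can lose silanol thermally. Opening 4 by irradiation at ambient temperature would be the first adjustment, but that is a change of conditions only.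

The fallback gives up the ring construction and buys ring A; it sets out from aldehyde 9 and comes back at phenol 18. 3,4,5-Trimethoxyphenol F1 (purchased) is brominated at one of its two equivalent ortho positions (NBS, MeCN, 0 °C) to give 2-bromo-3,4,5-trimethoxyphenol F2. O-Allylation (allyl bromide, K2CO3, acetone) gives allyl 2-bromo-3,4,5-trimethoxyphenyl ether F3. Bromine–lithium exchange (n-BuLi, THF, −78 °C) and addition of the aryllithium to 9 give (1RS,3R)-1-[6-(allyloxy)-2,3,4-trimethoxyphenyl]-3-(3,4-dimethoxyphenyl)-3-(triethylsilyloxy)propan-1-ol F4. Silylation (i-Pr3SiOTf, 2,6-lutidine, CH2Cl2, −78 °C) gives its triisopropylsilyl ether F5, and allyl removal (Pd(PPh3)4, morpholine, THF) gives 18.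

**Step 11 (Mitsunobu closure).** The most likely failure is partial ionisation of the activated para-methoxybenzylic oxygen before the phenoxide attacks. Substitution through the cation would erode the enantiomeric purity at C2, and proton loss toward the styrene would cost material.

The fallback moves stereocontrol from the substitution to a catalyst-controlled resolution; it sets out from 19 and comes back at 23. Compound 19 is cyclised and taken through steps 12 and 13 regardless of the erosion. The resulting 23, contaminated with (2R)-5,6,7,3',4'-pentamethoxyflavanone F6, is subjected to asymmetric transfer hydrogenation (RuCl[(R,R)-TsDPEN](p-cymene), HCO2H–Et3N, EtOAc, rt). This catalyst should deliver hydride to give the 4R carbinol, and does so fastest anti to the C2 aryl group, that is, on F6. F6 is thereby converted into (2R,4R)-2-(3,4-dimethoxyphenyl)-5,6,7-trimethoxychroman-4-ol F7, which is separated by chromatography from unreacted, enantioenriched 23.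

**Step 3 (deacetoxylation).** The most likely failure is at the electron-transfer stage. The vinylogous-ester carbonyl of a strained ring may accept an electron reluctantly, and the enolate-like species formed after loss of acetate is a destabilised four-membered cyclic 4π system, so over-reduction or ring cleavage can compete.

The fallback removes the oxygen by a radical chain that never reduces the carbonyl; it sets out from 2 and comes back at 4. Alcohol 2 is converted (PhOC(S)Cl, pyridine, CH2Cl2, 0 °C) into O-(2,3-dimethoxy-4-oxocyclobut-2-en-1-yl) O-phenyl carbonothioate F8. Barton–McCombie deoxygenation (Bu3SnH, Et3B, air, PhMe, rt) through the allylic, carbonyl-stabilised radical then gives 4 without heating.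

**Step 7 (acetylide addition).** The most likely failure is deprotonation of aldehyde 9 next to the carbonyl by the acetylide or by residual amide, followed by β-elimination of the silyloxy group. Acid-triggered rearrangement of the hydroxy ynol ether 12 during isolation is a second risk; this is met by silylating crude 12.

The fallback replaces the enolisable aldehyde by an amide electrophile; it sets out from ester 7 and comes back at 12. Ester 7 is converted (MeNH(OMe)·HCl, i-PrMgCl, THF, −20 °C) into Weinreb amide (3R)-3-(3,4-dimethoxyphenyl)-N-methoxy-N-methyl-3-(triethylsilyloxy)propanamide F9. Acetylide 11, made as in step 7, adds at −78 °C to a stable chelated adduct. Quenching into cold pH 7 buffer releases (5R)-5-(3,4-dimethoxyphenyl)-1-methoxy-5-(triethylsilyloxy)pent-1-yn-3-one F10, and 1,2-reduction (i-Bu2AlH, PhMe, −78 °C) gives 12.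

## Further compounds

F1 | step 9 | 3,4,5-trimethoxyphenol (purchased) | COc1cc(O)cc(OC)c1OC
F2 | step 9 | 2-bromo-3,4,5-trimethoxyphenol | COc1cc(O)c(Br)c(OC)c1OC
F3 | step 9 | allyl 2-bromo-3,4,5-trimethoxyphenyl ether | C=CCOc1cc(OC)c(OC)c(OC)c1Br
F4 | step 9 | (1RS,3R)-1-[6-(allyloxy)-2,3,4-trimethoxyphenyl]-3-(3,4-dimethoxyphenyl)-3-(triethylsilyloxy)propan-1-ol | C=CCOc1cc(OC)c(OC)c(OC)c1C(O)C[C@@H](O[Si](CC)(CC)CC)c1ccc(OC)c(OC)c1
F5 | step 9 | triisopropylsilyl ether of F4 at the C1 hydroxyl | C=CCOc1cc(OC)c(OC)c(OC)c1C(O[Si](C(C)C)(C(C)C)C(C)C)C[C@@H](O[Si](CC)(CC)CC)c1ccc(OC)c(OC)c1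
F6 | step 11 | (2R)-5,6,7,3',4'-pentamethoxyflavanone (minor enantiomer from a partly stereorandom closure) | COc1ccc([C@H]2CC(=O)c3c(cc(OC)c(OC)c3OC)O2)cc1OC
F7 | step 11 | (2R,4R)-2-(3,4-dimethoxyphenyl)-5,6,7-trimethoxychroman-4-ol | COc1ccc([C@H]2C[C@@H](O)c3c(cc(OC)c(OC)c3OC)O2)cc1OC
F8 | step 3 | O-(2,3-dimethoxy-4-oxocyclobut-2-en-1-yl) O-phenyl carbonothioate (racemic) | COC1=C(OC)C(=O)C1OC(=S)Oc1ccccc1
F9 | step 7 | (3R)-3-(3,4-dimethoxyphenyl)-N-methoxy-N-methyl-3-(triethylsilyloxy)propanamide | CON(C)C(=O)C[C@@H](O[Si](CC)(CC)CC)c1ccc(OC)c(OC)c1
F10 | step 7 | (5R)-5-(3,4-dimethoxyphenyl)-1-methoxy-5-(triethylsilyloxy)pent-1-yn-3-one | COC#CC(=O)C[C@@H](O[Si](CC)(CC)CC)c1ccc(OC)c(OC)c1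
A1 | alternative 1 | 5,6,7,3',4'-pentamethoxyflavone | COc1ccc(-c2cc(=O)c3c(cc(OC)c(OC)c3OC)o2)cc1OC
A2 | alternative 1 | 2-iodo-3,4,5-trimethoxyphenol | COc1cc(O)c(I)c(OC)c1OC
A3 | alternative 1 | 4-ethynyl-1,2-dimethoxybenzene | C#Cc1ccc(OC)c(OC)c1
A4 | alternative 1 | carbon monoxide | [C-]#[O+]
A5 | alternative 2 | (2S,4S)-2-(3,4-dimethoxyphenyl)-5,6,7-trimethoxychroman-4-ol | COc1ccc([C@@H]2C[C@H](O)c3c(cc(OC)c(OC)c3OC)O2)cc1OC
A6 | alternative 2 | (1S,3S)-1-(6-bromo-2,3,4-trimethoxyphenyl)-3-(3,4-dimethoxyphenyl)propane-1,3-diol | COc1ccc([C@@H](O)C[C@H](O)c2c(Br)cc(OC)c(OC)c2OC)cc1OC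
A7 | alternative 3 | (2S)-2-(3,4-dimethoxyphenyl)-5,6,7-trimethoxychromane | COc1ccc([C@@H]2CCc3c(cc(OC)c(OC)c3OC)O2)cc1OC
A8 | alternative 3 | 2-(hydroxymethyl)-3,4,5-trimethoxyphenol | COc1cc(O)c(CO)c(OC)c1OC
A9 | alternative 3 | 3,4-dimethoxystyrene | C=Cc1ccc(OC)c(OC)c1
A10 | alternative 3 | 3,4,5-trimethoxy-6-methylidenecyclohexa-2,4-dien-1-one | C=C1C(=O)C=C(OC)C(OC)=C1OC
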